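**Strategy.** Everything rests on disconnecting the C8–C9 ring-fusion bond of the cyclononadiene–tetrahydrofuran bicycle: C9 carries the oxidised one-carbon branch C10 and C8 carries C11 with its CH2O arms, the signature of an ester-enolate Claisen shift. An Ireland–Claisen contraction of a thirteen-membered allylic lactone forms this bond, closes the nine-membered carbocycle and sets C8 and C9 in one operation. The precursor is macrolactone 15: cis C3=C4, exo-methylene at C1, the (S)-linalool-derived C5 carbinol as its triethylsilyl ether, and an E C8=C11 olefin, fixed by an ester-based olefination, whose second CH2O arm is a PMB ether.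

Key step: step 12

Remark: atoms are numbered as in the target (C1 bears the exocyclic CH2, C1–C9 form the carbocycle, the ether ring is C9–C10–O–C11–C8, the dienyl chain is C12–C15); (S)-linalool of high enantiomeric purity and 4-methyl hydrogen itaconate are assumed to be purchasable.

Remark: C11 is set after the key step by reagent-controlled epoxidation and invertive ether closure, so only step 12 relies on substrate bias.

Step 1
Reactants: 1 (S)-linalool
Product: 2 (3S)-3,7-dimethyl-3-[(triethylsilyl)oxy]octa-1,6-diene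
Conditions: TESOTf, 2,6-lutidine, CH2Cl2, −78 → 0 °C
Reagents that add atoms: triethylsilyl trifluoromethanesulfonate, CC[Si](CC)(CC)OS(=O)(=O)C(F)(F)F
Why: Silylation of a hindered tertiary alcohol with a silyl triflate and a hindered pyridine base is routine and leaves the carbinol centre (C5 of the target) untouched.

Step 2
Reactants: 2 (3S)-3,7-dimethyl-3-[(triethylsilyl)oxy]octa-1,6-diene
Product: 3 (2S)-2-methyl-2-[(triethylsilyl)oxy]pentanedial
Conditions: O3, CH2Cl2, −78 °C; PPh3, −78 °C → rt
Reagents that add atoms: ozone, O=[O+][O-]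
Why: Exhaustive ozonolysis with reductive work-up cleaves both olefins and unmasks C4 and C8 as aldehydes that differ sharply in hindrance, the C4 aldehyde sitting on the quaternary silyloxy carbon and being non-enolisable.

Step 3
Reactants: 3 (2S)-2-methyl-2-[(triethylsilyl)oxy]pentanedial; 4 trimethyl 2-phosphonoacrylate
Product: 6 methyl (2E,6S)-2-{[(4-methoxybenzyl)oxy]methyl}-6-methyl-7-oxo-6-[(triethylsilyl)oxy]hept-2-enoate, via phosphonate carbanion 5 (not isolated)
Conditions: 4-MeOC6H4CH2OH, NaH, THF, 0 °C; 4, 0 °C; then 3 (1.0 equiv), −78 → 0 °C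
Reagents that add atoms: 4-methoxybenzyl alcohol, COc1ccc(CO)cc1
Why: Michael addition of the alkoxide to the vinylphosphonate gives an α-branched phosphonate carbanion whose Horner–Wadsworth–Emmons reaction should take only the unhindered C8 aldehyde and place the ester trans to the chain (E), so that the PMB-oxymethyl arm is cis to C7, any minor geometric isomer being removed by chromatography.

Step 4
Reactants: 6 methyl (2E,6S)-2-{[(4-methoxybenzyl)oxy]methyl}-6-methyl-7-oxo-6-[(triethylsilyl)oxy]hept-2-enoate
Product: 7 methyl (2E,6S)-2-{[(4-methoxybenzyl)oxy]methyl}-6-methyl-6-[(triethylsilyl)oxy]oct-2-en-7-ynoate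
Conditions: dimethyl (1-diazo-2-oxopropyl)phosphonate, K2CO3, MeOH, 0 °C → rt
Reagents that add atoms: dimethyl (1-diazo-2-oxopropyl)phosphonate, CC(=O)C(=[N+]=[N-])P(=O)(OC)OC
Why: The Ohira–Bestmann homologation converts the non-enolisable C4 aldehyde into the terminal alkyne (the new carbon is C3) under carbonate conditions that leave the trisubstituted enoate and the silyl ether alone.

Step 5
Reactants: 7 methyl (2E,6S)-2-{[(4-methoxybenzyl)oxy]methyl}-6-methyl-6-[(triethylsilyl)oxy]oct-2-en-7-ynoate
Product: 8 (2Z,6S)-2-{[(4-methoxybenzyl)oxy]methyl}-6-methyl-6-[(triethylsilyl)oxy]oct-2-en-7-yn-1-ol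
Conditions: DIBAL-H (2.5 equiv), CH2Cl2, −78 °C; Rochelle salt
Reagents that add atoms: none
Why: 1,2-Reduction of the enoate by DIBAL-H gives the allylic alcohol without touching the olefin geometry, so the free CH2OH (the future lactone arm) is trans to C7.

Step 6
Reactants: 9 4-methyl hydrogen itaconate
Product: 10 methyl 3-(hydroxymethyl)but-3-enoate
Conditions: BH3·THF (1.0 equiv), THF, −15 → 0 °C; H2O
Reagents that add atoms: none
Why: Borane reduction is chemoselective for the free carboxylic acid over the methyl ester and the electron-poor 1,1-disubstituted olefin, giving the alcohol that carries C2, C1 with its methylene, C9 and C10.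

Step 7
Reactants: 10 methyl 3-(hydroxymethyl)but-3-enoate
Product: 11 methyl 3-(bromomethyl)but-3-enoate
Conditions: CBr4, PPh3, CH2Cl2, 0 °C
Reagents that add atoms: carbon tetrabromide, BrC(Br)(Br)Br
Why: The Appel bromination is neutral, so the β,γ-unsaturated ester is not conjugated, and SN2 and SN2′ pathways give the same bromide because both allylic termini are CH2 groups.

Step 8
Reactants: 8 (2Z,6S)-2-{[(4-methoxybenzyl)oxy]methyl}-6-methyl-6-[(triethylsilyl)oxy]oct-2-en-7-yn-1-ol; 11 methyl 3-(bromomethyl)but-3-enoate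
Product: 12 methyl (7S,10Z)-12-hydroxy-11-{[(4-methoxybenzyl)oxy]methyl}-7-methyl-3-methylidene-7-[(triethylsilyl)oxy]dodec-10-en-5-ynoate
Conditions: CuI (20 mol%), n-Bu4NI (20 mol%), K2CO3, DMF, rt
Reagents that add atoms: none
Why: Copper-catalysed coupling of a terminal alkyne with an allylic bromide under carbonate conditions forms the C2–C3 bond of the skipped enyne, tolerates the free alcohol and the ester, and is regiochemically unambiguous for this symmetric allyl unit.

Step 9
Reactants: 12 methyl (7S,10Z)-12-hydroxy-11-{[(4-methoxybenzyl)oxy]methyl}-7-methyl-3-methylidene-7-[(triethylsilyl)oxy]dodec-10-en-5-ynoate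
Product: 13 methyl (5Z,7S,10Z)-12-hydroxy-11-{[(4-methoxybenzyl)oxy]methyl}-7-methyl-3-methylidene-7-[(triethylsilyl)oxy]dodeca-5,10-dienoate
Conditions: H2 (1 atm), Lindlar catalyst, quinoline, EtOAc, rt
Reagents that add atoms: none
Why: Lindlar semihydrogenation adds hydrogen syn to the alkyne only, which gives the cis C3=C4 olefin while the 1,1-disubstituted and trisubstituted olefins and the PMB ether are not reduced.

Step 10
Reactants: 13 methyl (5Z,7S,10Z)-12-hydroxy-11-{[(4-methoxybenzyl)oxy]methyl}-7-methyl-3-methylidene-7-[(triethylsilyl)oxy]dodeca-5,10-dienoate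
Product: 14 (5Z,7S,10Z)-12-hydroxy-11-{[(4-methoxybenzyl)oxy]methyl}-7-methyl-3-methylidene-7-[(triethylsilyl)oxy]dodeca-5,10-dienoic acid
Conditions: Me3SnOH, 1,2-dichloroethane, 80 °C; 0.1 M aq. HCl wash
Reagents that add atoms: trimethyltin hydroxide, C[Sn](C)(C)O
Why: Ester cleavage with trimethyltin hydroxide proceeds under nearly neutral conditions, which avoids base-mediated migration of the exo-methylene into conjugation with the carboxyl group.

Step 11
Reactants: 14 (5Z,7S,10Z)-12-hydroxy-11-{[(4-methoxybenzyl)oxy]methyl}-7-methyl-3-methylidene-7-[(triethylsilyl)oxy]dodeca-5,10-dienoic acid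
Product: 15 (6Z,8S,11E)-12-{[(4-methoxybenzyl)oxy]methyl}-8-methyl-4-methylidene-8-[(triethylsilyl)oxy]-1-oxacyclotrideca-6,11-dien-2-one
Conditions: PPh3, DIAD, toluene (2 mM, slow addition of 14), 0 °C → rt
Reagents that add atoms: none
Why: Mitsunobu macrolactonisation activates the primary allylic alcohol instead of the acyl group, so the β,γ-unsaturated acid cannot isomerise through a ketene or acylammonium species, and the thirteen-membered ring, stiffened by three olefins, should close at high dilution.

Step 12
Reactants: 15 (6Z,8S,11E)-12-{[(4-methoxybenzyl)oxy]methyl}-8-methyl-4-methylidene-8-[(triethylsilyl)oxy]-1-oxacyclotrideca-6,11-dien-2-one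
Product: 18 (1R,4Z,6S,9S)-9-{3-[(4-methoxybenzyl)oxy]prop-1-en-2-yl}-6-methyl-2-methylidene-6-[(triethylsilyl)oxy]cyclonon-4-ene-1-carboxylic acid, via silyl ketene acetal 16 (not isolated), via trimethylsilyl ester 17 (not isolated)
Conditions: LDA, THF–DMPU (4:1), −78 °C; TMSCl, −78 °C → rt, then 50 °C; 10% aq. citric acid
Reagents that add atoms: none
Why: LDA removes a C9 proton and O-silylation gives ketene acetal 16, in which C9=C10–O–CH2–C11=C8 is a 1,5-diene held inside the thirteen-membered ring, and a [3,3]-sigmatropic shift then forms C8–C9 as the O–CH2 bond breaks, the silyl ester 17 being hydrolysed to acid 18. The closest known reaction type is the Ireland–Claisen ring contraction of macrocyclic allylic lactones, which excises four ring atoms (here C10, the ring oxygen, its CH2 and C11). The nine-membered carbocycle is closed by the sigmatropic bond formation itself, a transannular C8–C9 union across the macrolactone, so no end-to-end cyclisation of a medium ring is needed. C8 and C9 are set together in a chair transition state: the E C8=C11 olefin places the C8–C7 bond equatorial and the ketene acetal with C1 anti to the ring oxygen (the geometry expected from enolisation in THF–DMPU) places the C9–C1 bond equatorial, which makes the two hydrogens anti and gives the trans C8/C9 relationship. The absolute sense (8S,9R in target numbering) has to come from the C5 stereocentre, which is expected to bias the conformation of the seven-atom tether and so the olefin face offered to the ketene acetal. The step thus needs chair over boat and one π-facial pairing, the first secured by the trans olefin and the short tether, the second only by C5, and this is the single place where the route carries real risk.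

Step 13
Reactants: 18 (1R,4Z,6S,9S)-9-{3-[(4-methoxybenzyl)oxy]prop-1-en-2-yl}-6-methyl-2-methylidene-6-[(triethylsilyl)oxy]cyclonon-4-ene-1-carboxylic acid
Product: 19 [(1R,4Z,6S,9S)-9-{3-[(4-methoxybenzyl)oxy]prop-1-en-2-yl}-6-methyl-2-methylidene-6-[(triethylsilyl)oxy]cyclonon-4-en-1-yl]methanol
Conditions: LiAlH4, Et2O, 0 °C → rt; Rochelle salt
Reagents that add atoms: none
Why: Hydride reduction of the acid proceeds through its carboxylate, which is not enolised, so C9 keeps its configuration and the exo-methylene stays out of conjugation while C10 reaches the alcohol level needed for the ether ring.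

Step 14
Reactants: 19 [(1R,4Z,6S,9S)-9-{3-[(4-methoxybenzyl)oxy]prop-1-en-2-yl}-6-methyl-2-methylidene-6-[(triethylsilyl)oxy]cyclonon-4-en-1-yl]methanol
Product: 20 C10-O-triethylsilyl ether of 19
Conditions: TESCl, imidazole, CH2Cl2, 0 °C
Reagents that add atoms: chlorotriethylsilane, CC[Si](Cl)(CC)CC
Why: Silylation masks the C10 hydroxyl as a primary TES ether, which can later be cleaved by mild acid in the presence of the tertiary TES and the TBDPS ethers.

Step 15
Reactants: 20 C10-O-triethylsilyl ether of 19
Product: 21 allylic alcohol 2-[cyclononenyl]prop-2-en-1-ol (20 without the PMB group)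
Conditions: DDQ, CH2Cl2–pH 7 buffer (10:1), 0 °C
Reagents that add atoms: none
Why: Oxidative cleavage of the PMB ether by DDQ under buffered conditions frees the allylic alcohol on C11 and should leave both silyl ethers and the skipped diene intact.

Step 16
Reactants: 21 allylic alcohol 2-[cyclononenyl]prop-2-en-1-ol (20 without the PMB group)
Product: 23 tert-butyldiphenylsilyl ether of epoxy alcohol 22, via epoxy alcohol 22 (not isolated)
Conditions: Ti(OiPr)4 (10 mol%), L-(+)-DIPT (12 mol%), t-BuOOH, 4 Å MS, CH2Cl2, −20 °C; P(OMe)3; then TBDPSCl, Et3N, DMAP, −20 → 0 °C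
Reagents that add atoms: tert-butyl hydroperoxide, CC(C)(C)OO; tert-butyl(chloro)diphenylsilane, CC(C)(C)[Si](Cl)(c1ccccc1)c1ccccc1
Why: Sharpless asymmetric epoxidation addresses only the olefin that bears a free allylic hydroxyl, L-(+)-tartrate should deliver oxygen with the usual sense for 2-substituted allylic alcohols to give the (11S)-epoxy alcohol under reagent control, and silylation in the same flask protects the sensitive 2,2-disubstituted epoxy alcohol and marks the original arm.

Step 17
Reactants: 23 tert-butyldiphenylsilyl ether of epoxy alcohol 22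
Product: 25 trans-fused tetrahydrofuran alcohol with CH2OH and CH2OTBDPS on C11, via hydroxy epoxide 24 (not isolated)
Conditions: CSA (0.2 equiv), CH2Cl2–MeOH (10:1), 0 °C
Reagents that add atoms: none
Why: Mild acid removes the primary TES ether selectively and the freed C10 hydroxyl opens the protonated epoxide at the quaternary carbon in a 5-exo-tet mode with inversion, which closes the trans-fused ether ring and fixes C11 with the silyloxymethyl arm cis to C7.

Step 18
Reactants: 25 trans-fused tetrahydrofuran alcohol with CH2OH and CH2OTBDPS on C11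
Product: 26 C12 aldehyde of 25
Conditions: Dess–Martin periodinane, pyridine, CH2Cl2, 0 °C → rt
Reagents that add atoms: none
Why: Dess–Martin oxidation converts the neopentyl primary alcohol into a non-enolisable aldehyde under neutral conditions, so no stereocentre is at risk.

Step 19
Reactants: 27 1-bromo-3-methylbut-2-ene
Product: 28 diethyl (3-methylbut-2-en-1-yl)phosphonate
Conditions: P(OEt)3, neat, 120 °C
Reagents that add atoms: triethyl phosphite, CCOP(OCC)OCC
Why: The Michaelis–Arbuzov reaction of a primary allylic bromide gives the allylic phosphonate by substitution at the unsubstituted terminus.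

Step 20
Reactants: 26 C12 aldehyde of 25; 28 diethyl (3-methylbut-2-en-1-yl)phosphonate
Product: 29 silyl-protected (12E)-diene
Conditions: 28 (1.5 equiv), n-BuLi (1.4 equiv), THF, −78 °C; then 26, −78 °C → rt
Reagents that add atoms: none
Why: Horner–Wadsworth–Emmons olefination with a lithiated allylic phosphonate reacts at its α-carbon (the γ-carbon is blocked by two methyl groups) and should give the E C12=C13 bond of the conjugated diene.

Step 21
Reactants: 29 silyl-protected (12E)-diene
Product: 30 diol (target without the stearoyl group)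
Conditions: TBAF, THF, rt → 40 °C
Reagents that add atoms: none
Why: Fluoride-mediated desilylation cleaves both the primary TBDPS and the tertiary TES ether, and no base-sensitive ester is present at this stage.

Step 22
Reactants: 30 diol (target without the stearoyl group); 31 stearic acid
Product: 32 CNP0274030.1
Conditions: EDC·HCl, DMAP, CH2Cl2, 0 °C → rt
Reagents that add atoms: none
Why: Steglich-type carbodiimide esterification acylates the primary hydroxyl and leaves the tertiary allylic C5 alcohol alone, and placing it last avoids ester participation in the epoxide opening and acyl migration between the two C11 arms.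

**Compound list**

1 | (S)-linalool | C=C[C@@](C)(O)CCC=C(C)C | starting material
2 | (3S)-3,7-dimethyl-3-[(triethylsilyl)oxy]octa-1,6-diene | C=C[C@@](C)(O[Si](CC)(CC)CC)CCC=C(C)C | intermediate
3 | (2S)-2-methyl-2-[(triethylsilyl)oxy]pentanedial | O=C[C@@](C)(O[Si](CC)(CC)CC)CCC=O | intermediate
4 | trimethyl 2-phosphonoacrylate (methyl 2-(dimethoxyphosphoryl)prop-2-enoate) | C=C(C(=O)OC)P(=O)(OC)OC | starting material
5 | sodium salt of the carbanion of methyl 2-(dimethoxyphosphoryl)-3-[(4-methoxybenzyl)oxy]propanoate | [Na+].COC(=O)[C-](COCc1ccc(OC)cc1)P(=O)(OC)OC | intermediate (not isolated)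
6 | methyl (2E,6S)-2-{[(4-methoxybenzyl)oxy]methyl}-6-methyl-7-oxo-6-[(triethylsilyl)oxy]hept-2-enoate | O=C[C@@](C)(O[Si](CC)(CC)CC)CC/C=C(\COCc1ccc(OC)cc1)C(=O)OC | intermediate
7 | methyl (2E,6S)-2-{[(4-methoxybenzyl)oxy]methyl}-6-methyl-6-[(triethylsilyl)oxy]oct-2-en-7-ynoate | C#C[C@@](C)(O[Si](CC)(CC)CC)CC/C=C(\COCc1ccc(OC)cc1)C(=O)OC | intermediate
8 | (2Z,6S)-2-{[(4-methoxybenzyl)oxy]methyl}-6-methyl-6-[(triethylsilyl)oxy]oct-2-en-7-yn-1-ol | C#C[C@@](C)(O[Si](CC)(CC)CC)CC/C=C(\COCc1ccc(OC)cc1)CO | intermediate
9 | 4-methyl hydrogen itaconate (4-methoxy-2-methylidene-4-oxobutanoic acid) | C=C(CC(=O)OC)C(=O)O | starting material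
10 | methyl 3-(hydroxymethyl)but-3-enoate | C=C(CO)CC(=O)OC | intermediate
11 | methyl 3-(bromomethyl)but-3-enoate | C=C(CBr)CC(=O)OC | intermediate
12 | methyl (7S,10Z)-12-hydroxy-11-{[(4-methoxybenzyl)oxy]methyl}-7-methyl-3-methylidene-7-[(triethylsilyl)oxy]dodec-10-en-5-ynoate | COC(=O)CC(=C)CC#C[C@@](C)(O[Si](CC)(CC)CC)CC/C=C(\COCc1ccc(OC)cc1)CO | intermediate
13 | methyl (5Z,7S,10Z)-12-hydroxy-11-{[(4-methoxybenzyl)oxy]methyl}-7-methyl-3-methylidene-7-[(triethylsilyl)oxy]dodeca-5,10-dienoate | COC(=O)CC(=C)C/C=C\[C@@](C)(O[Si](CC)(CC)CC)CC/C=C(\COCc1ccc(OC)cc1)CO | intermediate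
14 | (5Z,7S,10Z)-12-hydroxy-11-{[(4-methoxybenzyl)oxy]methyl}-7-methyl-3-methylidene-7-[(triethylsilyl)oxy]dodeca-5,10-dienoic acid (seco acid) | OC(=O)CC(=C)C/C=C\[C@@](C)(O[Si](CC)(CC)CC)CC/C=C(\COCc1ccc(OC)cc1)CO | intermediate
15 | (6Z,8S,11E)-12-{[(4-methoxybenzyl)oxy]methyl}-8-methyl-4-methylidene-8-[(triethylsilyl)oxy]-1-oxacyclotrideca-6,11-dien-2-one (thirteen-membered lactone, key-step precursor) | O=C1CC(=C)C/C=C\[C@@](C)(O[Si](CC)(CC)CC)CC/C=C(\COCc2ccc(OC)cc2)CO1 | intermediate
16 | trimethylsilyl ketene acetal of 15 (C9=C10 with C1 anti to the ring oxygen) | C[Si](C)(C)O/C1=C\C(=C)C/C=C\[C@@](C)(O[Si](CC)(CC)CC)CC/C=C(\COCc2ccc(OC)cc2)CO1 | intermediate (not isolated)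
17 | trimethylsilyl ester of 18 | C=C1C/C=C\[C@@](C)(O[Si](CC)(CC)CC)CC[C@@H]([C@H]1C(=O)O[Si](C)(C)C)C(=C)COCc1ccc(OC)cc1 | intermediate (not isolated)
18 | (1R,4Z,6S,9S)-9-{3-[(4-methoxybenzyl)oxy]prop-1-en-2-yl}-6-methyl-2-methylidene-6-[(triethylsilyl)oxy]cyclonon-4-ene-1-carboxylic acid (5S,8S,9R in target numbering; C8/C9 trans; key-step product) | C=C1C/C=C\[C@@](C)(O[Si](CC)(CC)CC)CC[C@@H]([C@H]1C(=O)O)C(=C)COCc1ccc(OC)cc1 | intermediate
19 | [(1R,4Z,6S,9S)-9-{3-[(4-methoxybenzyl)oxy]prop-1-en-2-yl}-6-methyl-2-methylidene-6-[(triethylsilyl)oxy]cyclonon-4-en-1-yl]methanol (C10 alcohol) | C=C1C/C=C\[C@@](C)(O[Si](CC)(CC)CC)CC[C@@H]([C@H]1CO)C(=C)COCc1ccc(OC)cc1 | intermediate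
20 | C10-O-triethylsilyl ether of 19 (configuration unchanged) | C=C1C/C=C\[C@@](C)(O[Si](CC)(CC)CC)CC[C@@H]([C@H]1CO[Si](CC)(CC)CC)C(=C)COCc1ccc(OC)cc1 | intermediate
21 | allylic alcohol: 20 with the PMB ether cleaved (C11 bears =CH2 and CH2OH) | C=C1C/C=C\[C@@](C)(O[Si](CC)(CC)CC)CC[C@@H]([C@H]1CO[Si](CC)(CC)CC)C(=C)CO | intermediate
22 | (11S)-epoxy alcohol: 2,2-disubstituted oxirane at C11 bearing CH2OH | C=C1C/C=C\[C@@](C)(O[Si](CC)(CC)CC)CC[C@@H]([C@H]1CO[Si](CC)(CC)CC)[C@]1(CO)CO1 | intermediate (not isolated)
23 | tert-butyldiphenylsilyl ether of 22 (same spatial arrangement at C11) | C=C1C/C=C\[C@@](C)(O[Si](CC)(CC)CC)CC[C@@H]([C@H]1CO[Si](CC)(CC)CC)[C@]1(CO[Si](c2ccccc2)(c2ccccc2)C(C)(C)C)CO1 | intermediate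
24 | hydroxy epoxide: 23 with the C10 hydroxyl free | C=C1C/C=C\[C@@](C)(O[Si](CC)(CC)CC)CC[C@@H]([C@H]1CO)[C@]1(CO[Si](c2ccccc2)(c2ccccc2)C(C)(C)C)CO1 | intermediate (not isolated)
25 | trans-fused tetrahydrofuran alcohol: C11 bears CH2OH (cis to H8) and CH2OTBDPS (cis to C7); C5 OTES | C=C1C/C=C\[C@@](C)(O[Si](CC)(CC)CC)CC[C@H]2[C@H]1CO[C@@]2(CO)CO[Si](c1ccccc1)(c1ccccc1)C(C)(C)C | intermediate
26 | aldehyde: 25 with the CH2OH arm oxidised to CHO (C12) | C=C1C/C=C\[C@@](C)(O[Si](CC)(CC)CC)CC[C@H]2[C@H]1CO[C@@]2(C=O)CO[Si](c1ccccc1)(c1ccccc1)C(C)(C)C | intermediate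
27 | 1-bromo-3-methylbut-2-ene (prenyl bromide) | CC(C)=CCBr | starting material
28 | diethyl (3-methylbut-2-en-1-yl)phosphonate | CCOP(=O)(CC=C(C)C)OCC | intermediate
29 | silyl-protected diene: C11 bears (1E)-4-methylpenta-1,3-dienyl and CH2OTBDPS; C5 OTES | C=C1C/C=C\[C@@](C)(O[Si](CC)(CC)CC)CC[C@H]2[C@H]1CO[C@@]2(/C=C/C=C(C)C)CO[Si](c1ccccc1)(c1ccccc1)C(C)(C)C | intermediate
30 | diol (5S,8S,9R,11R): target without the stearoyl group | C=C1C/C=C\[C@@](C)(O)CC[C@H]2[C@H]1CO[C@@]2(/C=C/C=C(C)C)CO | intermediate
31 | stearic acid | CCCCCCCCCCCCCCCCCC(=O)O | starting material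
32 | CNP0274030.1 (5S,8S,9R,11R in the numbering above; stearate of 30 at the C11 hydroxymethyl group) | C=C1C/C=C\[C@@](C)(O)CC[C@H]2[C@H]1CO[C@@]2(/C=C/C=C(C)C)COC(=O)CCCCCCCCCCCCCCCCC | target

**Step count.** Total: 22 steps. Longest linear sequence: 19 steps (steps 1–5, 8–18 and 20–22, from (S)-linalool); steps 6–7 and 19 are side branches.

**Steps most likely to fail**

1. Step 12. Enolisation may give the ketene acetal with C1 syn to the ring oxygen, or the shift may pass through a boat; either would invert C9 relative to C8. The remote C5 centre may also discriminate poorly between the two olefin faces. The fallback replaces substrate control by reagent control. Setting out from 15, soft enolisation with a C2-symmetric chiral bromoborane, (4S,5S)-2-bromo-1,3-bis{[3,5-bis(trifluoromethyl)phenyl]sulfonyl}-4,5-diphenyl-1,3,2-diazaborolidine (or its enantiomer, whichever proves matched with C5), and a tertiary amine chosen to fix the enolate geometry would give the boron ketene acetal F1. Its rearrangement between −20 °C and rt would give the acyloxyborane F2, and aqueous work-up would return acid 18, where the route continues.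

2. Step 11. Intermolecular esterification to diolide and oligomers may outrun ring closure, and the activated allylic oxyphosphonium species may be attacked at C8 (SN2′) or ionise. The fallback activates the carboxyl group instead of the alcohol. Setting out from 14, 2-methyl-6-nitrobenzoic anhydride, Et3N and DMAP in CH2Cl2 at high dilution and room temperature would give the mixed anhydride F3, which acylates the free allylic alcohol and rejoins the route at 15. The low temperature is meant to limit migration of the exo-methylene.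

3. Step 3. The phosphonate carbanion may fail to discriminate between the two aldehydes, residual alkoxide may start aldol chemistry of the dialdehyde, and the olefin may form with low E selectivity. The fallback addresses the two olefins of 2 one after the other. Setting out from 2, ozonolysis with one equivalent of ozone (Sudan III as end-point indicator; PPh3) should cleave only the electron-rich trisubstituted olefin and give the aldehyde F4. The Michael/Horner–Wadsworth–Emmons olefination with 4 and PMB alkoxide (through 5) would then give the enoate F5, which still carries the vinyl group. A second ozonolysis, now selective for the isolated vinyl group over the electron-poor enoate, would give 6, where the route is rejoined.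

**Further compounds**

F1 | step 12 | boron ketene acetal of 15 with the (4S,5S)-1,3-bis{[3,5-bis(trifluoromethyl)phenyl]sulfonyl}-4,5-diphenyl-1,3,2-diazaborolidin-2-yl group on the enolate oxygen | O(B1N(S(=O)(=O)c2cc(C(F)(F)F)cc(C(F)(F)F)c2)[C@@H](c2ccccc2)[C@H](c2ccccc2)N1S(=O)(=O)c1cc(C(F)(F)F)cc(C(F)(F)F)c1)/C1=C\C(=C)C/C=C\[C@@](C)(O[Si](CC)(CC)CC)CC/C=C(\COCc2ccc(OC)cc2)CO1
F2 | step 12 | acyloxyborane of 18 with the same diazaborolidine | C=C1C/C=C\[C@@](C)(O[Si](CC)(CC)CC)CC[C@@H]([C@H]1C(=O)OB1N(S(=O)(=O)c2cc(C(F)(F)F)cc(C(F)(F)F)c2)[C@@H](c2ccccc2)[C@H](c2ccccc2)N1S(=O)(=O)c1cc(C(F)(F)F)cc(C(F)(F)F)c1)C(=C)COCc1ccc(OC)cc1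
F3 | step 11 | mixed anhydride of 14 with 2-methyl-6-nitrobenzoic acid | Cc1cccc([N+](=O)[O-])c1C(=O)OC(=O)CC(=C)C/C=C\[C@@](C)(O[Si](CC)(CC)CC)CC/C=C(\COCc1ccc(OC)cc1)CO
F4 | step 3 | (4S)-4-methyl-4-[(triethylsilyl)oxy]hex-5-enal | C=C[C@@](C)(O[Si](CC)(CC)CC)CCC=O
F5 | step 3 | methyl (2E,6S)-2-{[(4-methoxybenzyl)oxy]methyl}-6-methyl-6-[(triethylsilyl)oxy]octa-2,7-dienoate | C=C[C@@](C)(O[Si](CC)(CC)CC)CC/C=C(\COCc1ccc(OC)cc1)C(=O)OC
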